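## Analysis of the target

The target is a C2-symmetric bibenzyl. Two catechol rings (ring A and ring A′) are joined through their C5 atoms by a CH2–CH2 bridge, and each carries a 1,2,2-trimethylcyclopentyl ring (ring B, ring B′) at C3.

The only stereocentres are the two quaternary benzylic carbons C1 of rings B and B′, both (S). They lie nine bonds apart and cannot influence each other, so each must be set in the absolute sense. The homodimeric constitution allows both to be made as one monomer.

In each ring B, C1 is flanked by a second fully substituted carbon, C2 (CMe2), and by an arene carbon with an ortho oxygen. C1 is therefore the most congested atom and C1–C2 the most crowded bond.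

The sensitive groups are the catechols, which oxidise in air to ortho-quinones, and the electron-rich arenes, which tend to react with electrophiles and halogen radicals on the ring rather than at a benzylic position. The bridge has no functional group, so its carbons must enter at a higher oxidation level.

The strategy rests on ring B. C1 has the ring neighbours C5 (a CH2 group) and C2, so the bonds C1–C5 and C2–C3 can come from a three-carbon trimethylenemethane unit (C5, C4, C3). This unit adds across an aryl(methyl)nitroalkene whose aryl-bearing carbon becomes C1 and whose nitro-bearing carbon becomes C2. The extra exocyclic carbon on C4 and the nitro group are afterwards exchanged for what the target needs.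

## Retrosynthetic reasoning

**18 to 17.** The four phenolic O–H bonds are traced back to methyl ethers. Methyl ethers withstand the organocopper, palladium and hot-alkali steps of the route, and a single Lewis-acid demethylation at the end releases the air-sensitive catechols only when nothing else remains to be done.

**17 to two molecules of 16.** The central CH2–CH2 bond is cut. This is the only cut that divides the molecule into two identical halves, so one monomer serves twice. The forward reaction is a reductive homocoupling of benzylic bromide 16 on zerovalent nickel. It must form the C–C bond faster than the benzyl intermediates are reduced to a methyl group.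

**16 to 15, and the origin of the bridge carbon.** The C–Br bond is made from the benzylic alcohol 15. Bromination of a methyl group on the finished dimethoxyarene was ruled out, because a ring this electron-rich is brominated on the nucleus in preference to the benzylic position. The bridge carbon is therefore carried from the beginning at the alcohol oxidation level, as a silyl ether, and it is the aldehyde carbon of starting material 1. This changes only a spectator substituent of the arene in the key step.

**15 to 13.** The ring methylene C4 is traced back to a ketone, removed by Wolff–Kishner reduction through hydrazone 14. The same hot alkali takes off the silyl ether, so no separate deprotection is needed. The carbonyl is placed at C4 because that is where the cycloaddition leaves its surplus carbon, and because a carbonyl there activates C2.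

**13 to 12 to 11 to 10.** The two C2–CH3 bonds are cut one after the other as conjugate additions of methylcopper reagents, with a Saegusa–Ito dehydrogenation of silyl enol ether 11 in between. The alternative would convert the nitro carbon into a ketone and replace its oxygen by two methyl groups with a methyltitanium Lewis acid. It was not taken for three reasons:
- it passes through a tertiary cation at C2, next to the aryl-bearing stereocentre; bridging by the electron-rich arene would give a phenonium ion with a mirror plane and so erode the enantiomeric purity;
- the Lewis acid threatens the exocyclic alkene and the benzylic silyl ether;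
- the conjugate additions keep C1 away from any cationic or enolisable position.

**10 to 9 to 8.** Enone 10 comes from β-nitro ketone 9 by β-elimination of the nitro group, and 9 from cycloadduct 8 by ozonolysis of the exocyclic methylene. The nitro group thus serves twice, first as the activator of the cycloaddition and then as the leaving group that turns C2 into the electrophilic β-carbon of an enone. No Nef reaction at a neopentyl position is required.

**8 to 6 and 7 (key disconnection).** The ring bonds C1–C5 and C2–C3 are cut. This makes the quaternary stereocentre in a conjugate addition to a strongly activated alkene, at a stage when C2 is still a CH group, so the two crowded carbons are not built in the same event. A cut at the aryl–C1 bond would instead require a coupling at a tertiary carbon next to CMe2. The forward reaction has to add the palladium-bound trimethylenemethane fragment from 7 to one face of nitroalkene 6.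

**6 to 5 to 3 and 4.** The C–N bond of 6 comes from radical nitration of the 1,1-disubstituted styrene 5. The aryl–alkenyl bond of 5 comes from a Suzuki–Miyaura coupling of bromide 3 with boronic ester 4. Both are short, reliable steps, so the risk of the route stays in the cycloaddition.

**3 to 2 to 1.** Silylation and reduction lead back to the commercial aldehyde 1, which already has the bromine, both methoxy groups and the bridge carbon in the correct positions.

## Alternatives that were turned down

**Alternative 1:** The cyclopentane is taken from the chiral pool and the arene is built around it. The starting acid is (1S,3R)-camphoric acid A1, which would be degraded to the alkynyl ketone A2.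
- Forward key step: the α-methoxy β-keto ester A3 adds to the alkyne carbon of A2 that carries the cyclopentyl group, its acetyl methyl condenses with the ketone of A2, and loss of the ester group aromatises the ring to phenol A4.
- For it: the stereocentre and the neighbouring CMe2 carbon are bought, not made. On enantiomeric purity and on the vicinal quaternary carbons this plan is stronger than the chosen one.
- Against it: the target needs the (1S) series, which corresponds to the less abundant antipode of the acid. One carboxyl group of A1 has to be removed and the other, on a neopentyl-type tertiary carbon, must be turned into an ynone over several functional-group steps. The annulation has to join a tertiary carbanion to an alkyne carbon with a quaternary substituent, which is the most crowded bond of the arene, in competition with 1,2-addition and with closure through the enol oxygen to a pyranone. A4 is still several steps from a monomer that can be dimerised.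
- Comparison: the chosen route accepts the risk of a catalytic asymmetric step and in return forms ring B and its stereocentre in one operation from a flat precursor, with fewer steps overall.

**Alternative 2:** Both aryl–C1 bonds are cut, with each arene tethered to its cyclopentene through the phenolic oxygen and the future C1 methyl carbon.
- Forward key step: the bibenzyl bis(aryl iodide) A5 undergoes two palladium-catalysed 5-exo Heck cyclisations under a chiral ligand, giving the bis-spiro dihydrobenzofuran A6.
- For it: both quaternary stereocentres arise in one catalytic operation on an assembled bibenzyl, and the tether fixes the regiochemistry. Pairing two stereocentres sends the minor events into a meso by-product and raises the enantiomeric purity of the C2-symmetric product. On this point it equals the chosen route, where dimerisation of 16 has the same effect.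
- Against it: the aryl group must insert at an alkene carbon that already adjoins the CMe2 carbon, so both crowded carbons meet in the carbopalladation. Afterwards each neopentyl O–CH2 bond must be cleaved reductively to reveal phenol and methyl in the presence of other aryl ethers, and the ring alkenes hydrogenated.
- Comparison: the chosen route makes C1 while C2 is still a CH group and needs no cleavage of a tether.

**Alternative 3:** Both aryl–bridge bonds are cut and the two bridge carbons come from acetylene A8.
- Forward key step: two molecules of the enantiopure aryl bromide A7 couple with both C–H bonds of A8 under palladium and copper catalysis to give diarylacetylene A9, which is then hydrogenated and demethylated.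
- For it: the union is a very dependable reaction and avoids the labile benzylic bromide 16. On this point it is stronger than the nickel homocoupling.
- Against it: it solves only the bridge. A7, with its quaternary stereocentre next to CMe2, still has to be made enantiopure by other means. The electron-rich bromide adds slowly to palladium, and mono-coupling and oxidative diyne formation would give wrong bridges.
- Comparison: the chosen route includes the solution for the stereocentre, brings the bridge carbon in with starting material 1, and needs no halogen on the finished arene.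

Key step: step 5

Assumption (chemistry): the antipode of the phosphoramidite ligand that leads to (1R,2S)-8 is fixed by a trial cycloaddition, since the sense of induction cannot be read from the substrate alone.

## Route

Step 1
Reactants: 1 3-bromo-4,5-dimethoxybenzaldehyde
Product: 2 (3-bromo-4,5-dimethoxyphenyl)methanol
Conditions: NaBH4, MeOH, 0 °C → rt
Reagents that add atoms: none
Why: Borohydride reduction of an aromatic aldehyde; the aryl bromide and the methyl ethers are inert, and the future bridge carbon is set at the alcohol oxidation level.

Step 2
Reactants: 2 (3-bromo-4,5-dimethoxyphenyl)methanol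
Product: 3 [(3-bromo-4,5-dimethoxyphenyl)methoxy](tert-butyl)dimethylsilane
Conditions: TBSCl, imidazole, DMF, rt
Reagents that add atoms: tert-butyl(chloro)dimethylsilane, CC(C)(C)[Si](C)(C)Cl
Why: Standard silylation of a primary benzylic alcohol; the silyl ether protects the hydroxyl group from the nitration, the organocopper reagents and the palladium steps.

Step 3
Reactants: 3 [(3-bromo-4,5-dimethoxyphenyl)methoxy](tert-butyl)dimethylsilane; 4 4,4,5,5-tetramethyl-2-(prop-1-en-2-yl)-1,3,2-dioxaborolane
Product: 5 tert-butyl{[3,4-dimethoxy-5-(prop-1-en-2-yl)phenyl]methoxy}dimethylsilane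
Conditions: Pd(dppf)Cl2 (cat.), K2CO3, 1,4-dioxane/H2O, 90 °C
Reagents that add atoms: none
Why: Suzuki–Miyaura coupling of an aryl bromide with an alkenylboronic ester; the ortho methoxy group hinders oxidative addition only slightly and the ferrocenyl bisphosphine ligand copes with such bromides.

Step 4
Reactants: 5 tert-butyl{[3,4-dimethoxy-5-(prop-1-en-2-yl)phenyl]methoxy}dimethylsilane
Product: 6 tert-butyl({3,4-dimethoxy-5-[(1E)-1-nitroprop-1-en-2-yl]phenyl}methoxy)dimethylsilane
Conditions: AgNO2, TEMPO (cat.), 4 Å molecular sieves, ClCH2CH2Cl, 70 °C
Reagents that add atoms: silver nitrite, [Ag+].[O-]N=O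
Why: Radical nitration of a styrene: NO2 released from AgNO2 adds to the terminal carbon, TEMPO captures the tertiary benzylic radical, and loss of the hydrogen next to the nitro group gives the conjugated nitroalkene, for which the (E) isomer with aryl trans to nitro is favoured; a known alkene nitration applied to an α-methylstyrene.

Step 5
Reactants: 6 tert-butyl({3,4-dimethoxy-5-[(1E)-1-nitroprop-1-en-2-yl]phenyl}methoxy)dimethylsilane; 7 2-[(trimethylsilyl)methyl]prop-2-en-1-yl acetate
Product: 8 tert-butyl({3,4-dimethoxy-5-[(1R,2S)-1-methyl-4-methylidene-2-nitrocyclopentyl]phenyl}methoxy)dimethylsilane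
Conditions: Pd(dba)2 (cat.), BINOL-derived phosphoramidite with a trans-2,5-di(2-naphthyl)pyrrolidine unit (cat., single antipode), toluene, rt → 45 °C, slow addition of 7
Reagents that add atoms: none
Why: Zerovalent palladium ionises the allylic acetate of 7 and the liberated acetate removes the silyl group, which gives the zwitterionic palladium–trimethylenemethane complex bound to the chiral phosphoramidite. Its carbanionic terminus adds to the β-carbon of nitroalkene 6 in a conjugate addition, forming C1–C5 and the quaternary centre C1 and leaving a nitronate. The nitronate carbon then attacks a terminus of the cationic η3-allylpalladium unit, an intramolecular allylic alkylation that closes the five-membered ring in the exo sense (palladium leaves outside the new ring), forms C2–C3 and returns zerovalent palladium. The closest known reaction type is the asymmetric palladium-catalysed trimethylenemethane (3+2) cycloaddition to β-aryl nitroalkenes and to β,β-disubstituted acceptors that give quaternary carbons. C1 is controlled by the ligand: the palladium that carries the phosphoramidite stays with the carbanion terminus and selects one enantioface of the β-carbon, and the ligand antipode is chosen so that C1 is (R) in 8, the arrangement that reads (S) in the target once C2 has become CMe2. C2 is set in the ring closure and should come out with nitro trans to aryl from the (E)-alkene, but it is of no consequence because step 6 makes it trigonal. The step needs β-regioselectivity, which the polarisation by the nitro group secures, and enantioface selectivity, which requires geometrically pure (E)-6 because the (Z) isomer would offer the opposite face to the same catalyst. The ortho methoxy group twists the arene out of the alkene plane, so the acceptor is less reactive than a simple β-nitrostyrene and 7 is added slowly to keep the trimethylenemethane complex from reacting with itself.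

Step 6
Reactants: 8 tert-butyl({3,4-dimethoxy-5-[(1R,2S)-1-methyl-4-methylidene-2-nitrocyclopentyl]phenyl}methoxy)dimethylsilane
Product: 10 (4S)-4-[5-({[tert-butyl(dimethyl)silyl]oxy}methyl)-2,3-dimethoxyphenyl]-4-methylcyclopent-2-en-1-one, via nitro ketone 9 (not isolated)
Conditions: O3, CH2Cl2, −78 °C (Sudan red end point); Me2S, −78 °C → rt; then Et3N, CH2Cl2, 0 °C → rt
Reagents that add atoms: ozone, [O-][O+]=O
Why: Ozonolysis cleaves the only alkene (the arene reacts far more slowly and the indicator dye marks the end point) to the β-nitro ketone, which loses the nitro group by E1cB elimination through the enolate on the side of the nitro carbon, a standard enone synthesis; the C2 stereocentre is erased and the quaternary carbon, which carries no hydrogen, is untouched.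

Step 7
Reactants: 10 (4S)-4-[5-({[tert-butyl(dimethyl)silyl]oxy}methyl)-2,3-dimethoxyphenyl]-4-methylcyclopent-2-en-1-one
Product: 11 tert-butyl[(3,4-dimethoxy-5-{(1S)-1,2-dimethyl-4-[(trimethylsilyl)oxy]cyclopent-3-en-1-yl}phenyl)methoxy]dimethylsilane
Conditions: Me2CuLi (from MeLi and CuI), TMSCl, THF, −78 °C; Et3N, cold aqueous NaHCO3 work-up
Reagents that add atoms: lithium dimethylcuprate, [Li+].C[Cu-]C; chlorotrimethylsilane, C[Si](C)(C)Cl
Why: Conjugate addition of a Gilman cuprate accelerated by TMSCl, which traps the enolate regiospecifically as the silyl enol ether; attack at a β-carbon next to a quaternary carbon is usual for 4,4-disubstituted cyclopentenones, and the configuration at the new methyl-bearing carbon does not matter because step 8 makes it trigonal.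

Step 8
Reactants: 11 tert-butyl[(3,4-dimethoxy-5-{(1S)-1,2-dimethyl-4-[(trimethylsilyl)oxy]cyclopent-3-en-1-yl}phenyl)methoxy]dimethylsilane
Product: 12 (4S)-4-[5-({[tert-butyl(dimethyl)silyl]oxy}methyl)-2,3-dimethoxyphenyl]-3,4-dimethylcyclopent-2-en-1-one
Conditions: Pd(OAc)2, MeCN, rt → 40 °C
Reagents that add atoms: none
Why: Saegusa–Ito oxidation: the silyl enol ether gives a palladium enolate, and β-hydride elimination can only take the hydrogen at the methyl-bearing carbon because the other α-carbon has a quaternary neighbour, so a single enone results.

Step 9
Reactants: 12 (4S)-4-[5-({[tert-butyl(dimethyl)silyl]oxy}methyl)-2,3-dimethoxyphenyl]-3,4-dimethylcyclopent-2-en-1-one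
Product: 13 (3S)-3-[5-({[tert-butyl(dimethyl)silyl]oxy}methyl)-2,3-dimethoxyphenyl]-3,4,4-trimethylcyclopentan-1-one
Conditions: Me2CuLi (from MeLi and CuI), BF3·OEt2, Et2O, −78 → −30 °C; aqueous NH4Cl
Reagents that add atoms: lithium dimethylcuprate, [Li+].C[Cu-]C
Why: Lewis-acid-promoted cuprate conjugate addition to a β,β-disubstituted cyclopentenone, a known way to build a CMe2 carbon next to an aryl-bearing quaternary carbon in 3,3,4,4-tetrasubstituted cyclopentanones; no cation and no enolisable position touches the stereocentre, so its configuration is retained.

Step 10
Reactants: 13 (3S)-3-[5-({[tert-butyl(dimethyl)silyl]oxy}methyl)-2,3-dimethoxyphenyl]-3,4,4-trimethylcyclopentan-1-one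
Product: 15 {3,4-dimethoxy-5-[(1S)-1,2,2-trimethylcyclopentyl]phenyl}methanol, via hydrazone 14 (not isolated)
Conditions: N2H4·H2O, diethylene glycol, 130 °C; then KOH, 195 °C (H2O and excess N2H4 distilled off)
Reagents that add atoms: none
Why: Wolff–Kishner reduction in the Huang-Minlon procedure: hydrazone 14 forms under neutral conditions, and hot KOH then drives the loss of N2 to the methylene group and cleaves the silyl ether by attack at silicon; the ketone is flanked by two unhindered CH2 groups and the stereocentre cannot epimerise.

Step 11
Reactants: 15 {3,4-dimethoxy-5-[(1S)-1,2,2-trimethylcyclopentyl]phenyl}methanol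
Product: 16 5-(bromomethyl)-1,2-dimethoxy-3-[(1S)-1,2,2-trimethylcyclopentyl]benzene
Conditions: PBr3, Et2O, 0 °C
Reagents that add atoms: phosphorus tribromide, BrP(Br)Br
Why: Conversion of a primary benzylic alcohol into the bromide by SN2 displacement on the phosphite ester at low temperature; the bromide is used at once because electron-rich benzylic bromides are labile.

Step 12
Reactants: 16 5-(bromomethyl)-1,2-dimethoxy-3-[(1S)-1,2,2-trimethylcyclopentyl]benzene (two molecules)
Product: 17 1,2-bis{3,4-dimethoxy-5-[(1S)-1,2,2-trimethylcyclopentyl]phenyl}ethane
Conditions: Ni(cod)2, DMF, rt → 40 °C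
Reagents that add atoms: none
Why: Reductive homocoupling of a benzylic bromide on zerovalent nickel: oxidative addition gives a benzylnickel bromide, which takes up a second molecule of 16, and reductive elimination forms the CH2–CH2 bond; both halves come from the same enantiomer, so the product is the C2-symmetric (S,S) compound, and any minor enantiomer ends mainly in a meso diastereomer that has to be removed.

Step 13
Reactants: 17 1,2-bis{3,4-dimethoxy-5-[(1S)-1,2,2-trimethylcyclopentyl]phenyl}ethane
Product: 18 5,5'-(ethane-1,2-diyl)bis{3-[(1S)-1,2,2-trimethylcyclopentyl]benzene-1,2-diol}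
Conditions: BBr3, CH2Cl2, −78 → 0 °C; then MeOH, H2O, under argon
Reagents that add atoms: none
Why: Lewis-acid cleavage of four aryl methyl ethers by BBr3 (bromide attacks the methyl group of the O–B complex); no stereocentre is touched, and the catechols are released only in the last step and worked up under inert gas because they oxidise in air.

## Compound list

1 | 3-bromo-4,5-dimethoxybenzaldehyde | COc1cc(C=O)cc(Br)c1OC | starting material
2 | (3-bromo-4,5-dimethoxyphenyl)methanol | COc1cc(CO)cc(Br)c1OC | intermediate
3 | [(3-bromo-4,5-dimethoxyphenyl)methoxy](tert-butyl)dimethylsilane | COc1cc(CO[Si](C)(C)C(C)(C)C)cc(Br)c1OC | intermediate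
4 | 4,4,5,5-tetramethyl-2-(prop-1-en-2-yl)-1,3,2-dioxaborolane (isopropenylboronic acid pinacol ester) | CC(=C)B1OC(C)(C)C(C)(C)O1 | starting material
5 | tert-butyl{[3,4-dimethoxy-5-(prop-1-en-2-yl)phenyl]methoxy}dimethylsilane | COc1cc(CO[Si](C)(C)C(C)(C)C)cc(C(C)=C)c1OC | intermediate
6 | tert-butyl({3,4-dimethoxy-5-[(1E)-1-nitroprop-1-en-2-yl]phenyl}methoxy)dimethylsilane | COc1cc(CO[Si](C)(C)C(C)(C)C)cc(/C(C)=C/[N+](=O)[O-])c1OC | intermediate
7 | 2-[(trimethylsilyl)methyl]prop-2-en-1-yl acetate | CC(=O)OCC(=C)C[Si](C)(C)C | starting material
8 | tert-butyl({3,4-dimethoxy-5-[(1R,2S)-1-methyl-4-methylidene-2-nitrocyclopentyl]phenyl}methoxy)dimethylsilane (nitro trans to aryl) | C[C@@]1(CC(=C)C[C@@H]1[N+](=O)[O-])c1cc(CO[Si](C)(C)C(C)(C)C)cc(OC)c1OC | intermediate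
9 | (3R,4S)-3-[5-({[tert-butyl(dimethyl)silyl]oxy}methyl)-2,3-dimethoxyphenyl]-3-methyl-4-nitrocyclopentan-1-one (not isolated) | C[C@@]1(CC(=O)C[C@@H]1[N+](=O)[O-])c1cc(CO[Si](C)(C)C(C)(C)C)cc(OC)c1OC | intermediate
10 | (4S)-4-[5-({[tert-butyl(dimethyl)silyl]oxy}methyl)-2,3-dimethoxyphenyl]-4-methylcyclopent-2-en-1-one | C[C@@]1(CC(=O)C=C1)c1cc(CO[Si](C)(C)C(C)(C)C)cc(OC)c1OC | intermediate
11 | tert-butyl[(3,4-dimethoxy-5-{(1S)-1,2-dimethyl-4-[(trimethylsilyl)oxy]cyclopent-3-en-1-yl}phenyl)methoxy]dimethylsilane (either epimer at the CH–CH3 carbon serves) | C[C@@]1(CC(O[Si](C)(C)C)=CC1C)c1cc(CO[Si](C)(C)C(C)(C)C)cc(OC)c1OC | intermediate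
12 | (4S)-4-[5-({[tert-butyl(dimethyl)silyl]oxy}methyl)-2,3-dimethoxyphenyl]-3,4-dimethylcyclopent-2-en-1-one | C[C@@]1(CC(=O)C=C1C)c1cc(CO[Si](C)(C)C(C)(C)C)cc(OC)c1OC | intermediate
13 | (3S)-3-[5-({[tert-butyl(dimethyl)silyl]oxy}methyl)-2,3-dimethoxyphenyl]-3,4,4-trimethylcyclopentan-1-one | C[C@@]1(CC(=O)CC1(C)C)c1cc(CO[Si](C)(C)C(C)(C)C)cc(OC)c1OC | intermediate
14 | hydrazone of (3S)-3-[5-({[tert-butyl(dimethyl)silyl]oxy}methyl)-2,3-dimethoxyphenyl]-3,4,4-trimethylcyclopentan-1-one (not isolated) | C[C@@]1(CC(=NN)CC1(C)C)c1cc(CO[Si](C)(C)C(C)(C)C)cc(OC)c1OC | intermediate
15 | {3,4-dimethoxy-5-[(1S)-1,2,2-trimethylcyclopentyl]phenyl}methanol | C[C@@]1(CCCC1(C)C)c1cc(CO)cc(OC)c1OC | intermediate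
16 | 5-(bromomethyl)-1,2-dimethoxy-3-[(1S)-1,2,2-trimethylcyclopentyl]benzene | C[C@@]1(CCCC1(C)C)c1cc(CBr)cc(OC)c1OC | intermediate
17 | 1,2-bis{3,4-dimethoxy-5-[(1S)-1,2,2-trimethylcyclopentyl]phenyl}ethane | C[C@@]1(CCCC1(C)C)c1cc(CCc2cc(OC)c(OC)c([C@@]3(C)CCCC3(C)C)c2)cc(OC)c1OC | intermediate
18 | 5,5'-(ethane-1,2-diyl)bis{3-[(1S)-1,2,2-trimethylcyclopentyl]benzene-1,2-diol} | CC1(C)CCC[C@]1(C)c1cc(CCc2cc(O)c(O)c([C@@]3(C)CCCC3(C)C)c2)cc(O)c1O | target

## Step count and least certain steps

Total step count: 13. Longest linear sequence: 13 steps, from 1 to 18; compounds 4 and 7 are bought.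

**Step 5 (key step).** The conjugate addition of the trimethylenemethane carbanion may be too slow at the twisted β,β-disubstituted nitroalkene, so that the donor is used up by protodesilylation and self-reaction. The ligand may also distinguish poorly between aryl and methyl at the β-carbon, giving low facial selectivity.

Fallback: it sets out from bromide 3. Bromine–lithium exchange (n-BuLi, THF, −78 °C), B(OiPr)3 and mild aqueous hydrolysis should give [5-({[tert-butyl(dimethyl)silyl]oxy}methyl)-2,3-dimethoxyphenyl]boronic acid F1. Asymmetric conjugate addition of F1 to 3-methylcyclopent-2-en-1-one with Pd(OCOCF3)2 and the antipode of a tert-butyl pyridine–oxazoline ligand that gives the (R) ketone (ClCH2CH2Cl, H2O, 60 °C) should give (3R)-3-[5-({[tert-butyl(dimethyl)silyl]oxy}methyl)-2,3-dimethoxyphenyl]-3-methylcyclopentan-1-one F2. Dehydrogenation with IBX in DMSO can only occur on the side away from the quaternary carbon and returns to the route at enone 10. The weak point of this fallback is the ortho substituent of the boronic acid.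

**Step 4.** Geometric and positional control may be lost: the (Z) isomer may form, or a methyl hydrogen may be removed in place of the hydrogen next to the nitro group, which gives the deconjugated allylic nitro isomer.

Fallback: it sets out from bromide 3. Bromine–lithium exchange and acylation with N-methoxy-N-methylacetamide should give 1-[5-({[tert-butyl(dimethyl)silyl]oxy}methyl)-2,3-dimethoxyphenyl]ethan-1-one F3. A Henry reaction in neat nitromethane with catalytic DBU should give racemic 2-[5-({[tert-butyl(dimethyl)silyl]oxy}methyl)-2,3-dimethoxyphenyl]-1-nitropropan-2-ol F4. Dehydration with MsCl and Et3N, with the amine left to equilibrate the product to the conjugated (E) isomer, returns to the route at nitroalkene 6. The C=C bond is then built by condensation and not by radical nitration; the unfavourable equilibrium of the ketone nitroaldol is the price.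

**Step 9.** C–C bond formation may fail at the β-carbon, which already carries a methyl group and adjoins the quaternary carbon. The cuprate would then act as a base or add to the carbonyl group.

Fallback: it sets out from enone 12. Reduction with NaBH4 and CeCl3·7H2O in MeOH should give (4S)-4-[5-({[tert-butyl(dimethyl)silyl]oxy}methyl)-2,3-dimethoxyphenyl]-3,4-dimethylcyclopent-2-en-1-ol F5. Hydroxyl-directed Simmons–Smith cyclopropanation (Et2Zn, CH2I2, CH2Cl2) should give (4S)-4-[5-({[tert-butyl(dimethyl)silyl]oxy}methyl)-2,3-dimethoxyphenyl]-4,5-dimethylbicyclo[3.1.0]hexan-2-ol F6. Oxidation with Dess–Martin periodinane should give (4S)-4-[5-({[tert-butyl(dimethyl)silyl]oxy}methyl)-2,3-dimethoxyphenyl]-4,5-dimethylbicyclo[3.1.0]hexan-2-one F7. Reductive opening of the cyclopropyl ketone with SmI2 (THF, HMPA, t-BuOH) should cleave the external cyclopropane bond, which overlaps best with the carbonyl group, turn the cyclopropane CH2 into the second methyl group and return to the route at ketone 13. The crowded carbon is then attacked by an electrophilic carbenoid delivered from the neighbouring hydroxyl group.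

**Step 10.** Hot alkali may demethylate the aryl methyl ethers by nucleophilic attack, and the silyl group may be removed incompletely, giving phenolic mixtures.

Fallback: it sets out from ketone 13. Condensation with TsNHNH2 in EtOH should give the 4-methylbenzenesulfonylhydrazone of 13, F8. Reduction with catecholborane (CHCl3, 0 °C), followed by NaOAc·3H2O at reflux, should give tert-butyl({3,4-dimethoxy-5-[(1S)-1,2,2-trimethylcyclopentyl]phenyl}methoxy)dimethylsilane F9. Desilylation with TBAF in THF returns to the route at alcohol 15. No strong base and no high temperature are involved.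

**Step 12.** The electron-rich benzylic bromide may decompose by solvolysis or self-alkylation of the arene before it couples, or the benzyl intermediates may be reduced to the methylarene. In addition, the statistical pairing sends any minor enantiomer into the meso diastereomer, so the enantiomeric purity should be raised by crystallisation at 10 or 15 before this step if needed.

Fallback: it sets out from alcohol 15. Oxidation with MnO2 in CH2Cl2 should give 3,4-dimethoxy-5-[(1S)-1,2,2-trimethylcyclopentyl]benzaldehyde F10. McMurry coupling (TiCl4, Zn, THF, reflux) should give (E)-1,2-bis{3,4-dimethoxy-5-[(1S)-1,2,2-trimethylcyclopentyl]phenyl}ethene F11. Hydrogenation (H2, Pd/C, EtOAc) returns to the route at 17. No benzylic halide is needed.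

## Further compounds

F1 | step 5 | [5-({[tert-butyl(dimethyl)silyl]oxy}methyl)-2,3-dimethoxyphenyl]boronic acid | COc1cc(CO[Si](C)(C)C(C)(C)C)cc(B(O)O)c1OC
F2 | step 5 | (3R)-3-[5-({[tert-butyl(dimethyl)silyl]oxy}methyl)-2,3-dimethoxyphenyl]-3-methylcyclopentan-1-one | C[C@@]1(CC(=O)CC1)c1cc(CO[Si](C)(C)C(C)(C)C)cc(OC)c1OC
F3 | step 4 | 1-[5-({[tert-butyl(dimethyl)silyl]oxy}methyl)-2,3-dimethoxyphenyl]ethan-1-one | COc1cc(CO[Si](C)(C)C(C)(C)C)cc(C(C)=O)c1OC
F4 | step 4 | 2-[5-({[tert-butyl(dimethyl)silyl]oxy}methyl)-2,3-dimethoxyphenyl]-1-nitropropan-2-ol (racemic) | COc1cc(CO[Si](C)(C)C(C)(C)C)cc(C(C)(O)C[N+](=O)[O-])c1OC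
F5 | step 9 | (4S)-4-[5-({[tert-butyl(dimethyl)silyl]oxy}methyl)-2,3-dimethoxyphenyl]-3,4-dimethylcyclopent-2-en-1-ol (carbinol epimers) | C[C@@]1(CC(O)C=C1C)c1cc(CO[Si](C)(C)C(C)(C)C)cc(OC)c1OC
F6 | step 9 | (4S)-4-[5-({[tert-butyl(dimethyl)silyl]oxy}methyl)-2,3-dimethoxyphenyl]-4,5-dimethylbicyclo[3.1.0]hexan-2-ol (cyclopropane cis to hydroxyl) | C[C@@]1(CC(O)C2CC21C)c1cc(CO[Si](C)(C)C(C)(C)C)cc(OC)c1OC
F7 | step 9 | (4S)-4-[5-({[tert-butyl(dimethyl)silyl]oxy}methyl)-2,3-dimethoxyphenyl]-4,5-dimethylbicyclo[3.1.0]hexan-2-one | C[C@@]1(CC(=O)C2CC21C)c1cc(CO[Si](C)(C)C(C)(C)C)cc(OC)c1OC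
F8 | step 10 | 4-methylbenzenesulfonylhydrazone of (3S)-3-[5-({[tert-butyl(dimethyl)silyl]oxy}methyl)-2,3-dimethoxyphenyl]-3,4,4-trimethylcyclopentan-1-one | C[C@@]1(CC(=NNS(=O)(=O)c2ccc(C)cc2)CC1(C)C)c1cc(CO[Si](C)(C)C(C)(C)C)cc(OC)c1OC
F9 | step 10 | tert-butyl({3,4-dimethoxy-5-[(1S)-1,2,2-trimethylcyclopentyl]phenyl}methoxy)dimethylsilane | C[C@@]1(CCCC1(C)C)c1cc(CO[Si](C)(C)C(C)(C)C)cc(OC)c1OC
F10 | step 12 | 3,4-dimethoxy-5-[(1S)-1,2,2-trimethylcyclopentyl]benzaldehyde | C[C@@]1(CCCC1(C)C)c1cc(C=O)cc(OC)c1OC
F11 | step 12 | (E)-1,2-bis{3,4-dimethoxy-5-[(1S)-1,2,2-trimethylcyclopentyl]phenyl}ethene | C[C@@]1(CCCC1(C)C)c1cc(/C=C/c2cc(OC)c(OC)c([C@@]3(C)CCCC3(C)C)c2)cc(OC)c1OC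
A1 | alternative 1 | (1S,3R)-1,2,2-trimethylcyclopentane-1,3-dicarboxylic acid ((1S,3R)-camphoric acid) | C[C@@]1(CC[C@@H](C(=O)O)C1(C)C)C(=O)O
A2 | alternative 1 | 1,1-dimethoxy-4-[(1S)-1,2,2-trimethylcyclopentyl]but-3-yn-2-one | COC(OC)C(=O)C#C[C@@]1(C)CCCC1(C)C
A3 | alternative 1 | methyl 2-methoxy-3-oxobutanoate | COC(C(C)=O)C(=O)OC
A4 | alternative 1 | 5-(dimethoxymethyl)-2-methoxy-3-[(1S)-1,2,2-trimethylcyclopentyl]phenol | COC(OC)c1cc(O)c(OC)c([C@@]2(C)CCCC2(C)C)c1
A5 | alternative 2 | 1,2-bis{4-[(5,5-dimethylcyclopent-1-en-1-yl)methoxy]-3-iodo-5-methoxyphenyl}ethane | COc1cc(CCc2cc(OC)c(OCC3=CCCC3(C)C)c(I)c2)cc(I)c1OCC1=CCCC1(C)C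
A6 | alternative 2 | 1,2-bis[(3R)-7-methoxy-5',5'-dimethyl-2H-spiro[1-benzofuran-3,1'-cyclopentan]-2'-en-5-yl]ethane | COc1cc(CCc3cc(OC)c4OC[C@@]5(C=CCC5(C)C)c4c3)cc2c1OC[C@@]21C=CCC1(C)C
A7 | alternative 3 | 5-bromo-1,2-dimethoxy-3-[(1S)-1,2,2-trimethylcyclopentyl]benzene | COc1cc(Br)cc([C@@]2(C)CCCC2(C)C)c1OC
A8 | alternative 3 | acetylene | C#C
A9 | alternative 3 | bis{3,4-dimethoxy-5-[(1S)-1,2,2-trimethylcyclopentyl]phenyl}acetylene | COc1cc(C#Cc2cc(OC)c(OC)c([C@@]3(C)CCCC3(C)C)c2)cc([C@@]2(C)CCCC2(C)C)c1OC
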